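## Retrosynthetic overview

1. The target comes from its octa-MOM ether by acid cleavage; the aryl ketone comes from a silyl-protected carbinol, and the C8–cyclohexene bond from a late Suzuki–Miyaura union of a cyclohexenyl boronate with an 8-bromo-3-prenylflavone.
2. The boronate comes from a kinetic enol triflate of a 2,3,5-trisubstituted cyclohexanone, itself made by copper-catalysed aryl-Grignard conjugate addition and aldol trapping on (S)-5-methylcyclohexenone.
3. (S)-5-Methylcyclohexenone comes from an organocatalytic Michael/aldol condensation of crotonaldehyde with methyl acetoacetate (carbocycle, formed first).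
4. The bromoflavone comes from C3 prenylation of a flavone made by 6-endo cyclisation of an o-hydroxyaryl ynone (pyranone ring, formed second), from a brominated salicylaldehyde and an arylacetylene.
5. All four arenes come from resorcinol through its bis-MOM ether (bromination, ortho-lithiation, Ir-catalysed C–H borylation/oxidation).

Abbreviations: MOM = CH2OCH3 (MOMO = methoxymethoxy); prenyl = 3-methylbut-2-en-1-yl; TBS = tert-butyldimethylsilyl; pin = pinacolato.

Assumption: the carbinol carbon made in step 7 (it becomes the ketone carbon in step 21), C2 of 11, C1 of 12 and the carbinol carbon of 29 form as epimer mixtures of no consequence and are left undefined in names and SMILES; organometallic bases are used as purchased solutions.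

## Route

Step 1
Reactants: 1 resorcinol
Product: 2 1,3-bis(methoxymethoxy)benzene
Conditions: MOMCl (2.5 equiv), iPr2NEt, CH2Cl2, 0 °C → rt
Reagents that add atoms: chloromethyl methyl ether, COCCl
Why: Williamson-type O-alkylation (MOM protection) caps both phenols with groups that direct ortho-metalation and survive the basic and organometallic steps.

Step 2
Reactants: 2 1,3-bis(methoxymethoxy)benzene
Product: 3 1-bromo-2,4-bis(methoxymethoxy)benzene
Conditions: NBS (1.0 equiv), MeCN, 0 °C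
Reagents that add atoms: N-bromosuccinimide, O=C1CCC(=O)N1Br
Why: Electrophilic aromatic bromination goes to C4 (para to one ether, ortho to the other) because the C2 position between the two ethers is shielded.

Step 3
Reactants: 2 1,3-bis(methoxymethoxy)benzene; 4 1-bromo-3-methylbut-2-ene
Product: 6 1,3-bis(methoxymethoxy)-2-prenylbenzene, via aryllithium 5 (not isolated)
Conditions: n-BuLi, THF, 0 °C → rt; CuI (10 mol%), 4, −78 °C → rt
Reagents that add atoms: none
Why: Directed ortho-metalation at the doubly activated C2 followed by copper-assisted SN2 allylation gives the linear prenyl arene.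

Step 4
Reactants: 6 1,3-bis(methoxymethoxy)-2-prenylbenzene
Product: 8 2,4-bis(methoxymethoxy)-3-prenylbenzaldehyde, via aryllithium 7 (not isolated)
Conditions: n-BuLi, TMEDA, THF, −20 → 0 °C; DMF, −78 °C → rt; H2O
Reagents that add atoms: N,N-dimethylformamide, CN(C)C=O
Why: A second directed ortho-metalation next to a MOM ether and Bouveault-type formylation with DMF install the aldehyde at C4.

Step 5
Reactants: 9 (E)-but-2-enal; 10 methyl 3-oxobutanoate
Product: 12 methyl (6S)-6-methyl-2-oxocyclohex-3-ene-1-carboxylate, via Michael adduct 11 (not isolated)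
Conditions: (R)-2-{bis[3,5-bis(trifluoromethyl)phenyl](trimethylsilyloxy)methyl}pyrrolidine (10 mol%), PhCO2H (10 mol%), toluene, rt; then TsOH·H2O (20 mol%), 80 °C
Reagents that add atoms: none
Why: Iminium-ion organocatalytic Michael addition then acid-catalysed intramolecular aldol condensation (Jørgensen cyclohexenone synthesis); the keto ester adds to the enal β-carbon on the face opposite the diaryl(silyloxy)methyl group of the (R)-catalyst, which by the usual shielding model sets the methyl-bearing centre as S.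

Step 6
Reactants: 12 methyl (6S)-6-methyl-2-oxocyclohex-3-ene-1-carboxylate
Product: 13 (5S)-5-methylcyclohex-2-en-1-one
Conditions: LiCl, H2O, DMSO, 140 °C
Reagents that add atoms: none
Why: Krapcho dealkoxycarbonylation removes the ester; the β-stereocentre is not enolisable, so it is retained.

Step 7
Reactants: 3 1-bromo-2,4-bis(methoxymethoxy)benzene; 13 (5S)-5-methylcyclohex-2-en-1-one; 8 2,4-bis(methoxymethoxy)-3-prenylbenzaldehyde
Product: 16 (2S,3S,5S)-3-[2,4-bis(MOMO)phenyl]-2-{hydroxy[2,4-bis(MOMO)-3-prenylphenyl]methyl}-5-methylcyclohexan-1-one, via aryl Grignard reagent 14 (not isolated), via magnesium enolate 15 (not isolated)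
Conditions: 3, Mg, THF, 40 °C; CuBr·SMe2 (10 mol%), 13, THF, −40 °C; then 8, −78 °C; H2O
Reagents that add atoms: none
Why: Copper-catalysed conjugate addition with aldol trapping (three-component coupling): the aryl group adds anti to the C5 methyl (trans-3,5) and the enolate attacks the aldehyde anti to the new C3 aryl (trans-2,3), fixing all three ring stereocentres.

Step 8
Reactants: 16 aldol adduct (2S,3S,5S)
Product: 17 (2S,3S,5S)-3-[2,4-bis(MOMO)phenyl]-2-{(TBS-oxy)[2,4-bis(MOMO)-3-prenylphenyl]methyl}-5-methylcyclohexan-1-one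
Conditions: TBSOTf, 2,6-lutidine, CH2Cl2, −78 → 0 °C
Reagents that add atoms: tert-butyldimethylsilyl trifluoromethanesulfonate, CC(C)(C)[Si](C)(C)OS(=O)(=O)C(F)(F)F
Why: O-Silylation blocks retro-aldol cleavage and keeps the future ketone carbon at the alcohol oxidation level so that the ring ketone can be enolised selectively.

Step 9
Reactants: 17 silyl ether (2S,3S,5S)
Product: 19 (3S,5S,6S)-5-[2,4-bis(MOMO)phenyl]-6-{(TBS-oxy)[2,4-bis(MOMO)-3-prenylphenyl]methyl}-3-methylcyclohex-1-en-1-yl trifluoromethanesulfonate, via potassium enolate 18 (not isolated)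
Conditions: KN(SiMe3)2, THF, −78 °C; PhNTf2, −78 → 0 °C
Reagents that add atoms: N-phenylbis(trifluoromethanesulfonimide), O=S(=O)(N(c1ccccc1)S(=O)(=O)C(F)(F)F)C(F)(F)F
Why: Kinetic deprotonation at the unhindered C6 methylene and O-triflation place the double bond away from the substituted α-carbon, whose configuration is untouched.

Step 10
Reactants: 19 enol triflate (3S,5S,6S)
Product: 20 2-[(3S,5S,6R)-5-[2,4-bis(MOMO)phenyl]-6-{(TBS-oxy)[2,4-bis(MOMO)-3-prenylphenyl]methyl}-3-methylcyclohex-1-en-1-yl]-4,4,5,5-tetramethyl-1,3,2-dioxaborolane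
Conditions: B2pin2, PdCl2(PPh3)2 (5 mol%), PPh3 (10 mol%), KOPh, toluene, 50 °C
Reagents that add atoms: bis(pinacolato)diboron, CC1(C)OB(OC1(C)C)B1OC(C)(C)C(C)(C)O1
Why: Miyaura borylation turns the alkenyl triflate into a bench-stable alkenyl boronate (the 6S → 6R change is only a CIP priority change).

Step 11
Reactants: 2 1,3-bis(methoxymethoxy)benzene
Product: 22 3,5-bis(methoxymethoxy)phenol, via aryl boronate 21 (not isolated)
Conditions: [Ir(OMe)(cod)]2 (1 mol%), 4,4'-di-tert-butyl-2,2'-bipyridine (2 mol%), B2pin2, THF, 80 °C; then H2O2, aq NaOH, 0 °C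
Reagents that add atoms: hydrogen peroxide, OO (phenol oxygen); bis(pinacolato)diboron, CC1(C)OB(OC1(C)C)B1OC(C)(C)C(C)(C)O1 (boryl group of 21 only)
Why: Sterically controlled iridium-catalysed C–H borylation hits C5, the only position without an ortho substituent, and oxidation of the C–B bond gives the phloroglucinol pattern.

Step 12
Reactants: 22 3,5-bis(methoxymethoxy)phenol
Product: 23 2-hydroxy-4,6-bis(methoxymethoxy)benzaldehyde
Conditions: MgCl2, Et3N, (CH2O)n, MeCN, reflux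
Reagents that add atoms: formaldehyde (as paraformaldehyde), C=O
Why: Magnesium-mediated ortho-formylation (Casnati–Skattebøl) is specific for the position next to the free phenol, and the two such positions are equivalent.

Step 13
Reactants: 23 2-hydroxy-4,6-bis(methoxymethoxy)benzaldehyde
Product: 24 3-bromo-2-hydroxy-4,6-bis(methoxymethoxy)benzaldehyde
Conditions: NBS (1.0 equiv), CH2Cl2, −20 °C
Reagents that add atoms: N-bromosuccinimide, O=C1CCC(=O)N1Br
Why: Electrophilic bromination is directed ortho to the free phenol (C3), which is also less hindered than C5 between two MOM ethers.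

Step 14
Reactants: 3 1-bromo-2,4-bis(methoxymethoxy)benzene; 25 ethynyltrimethylsilane
Product: 26 {[2,4-bis(methoxymethoxy)phenyl]ethynyl}trimethylsilane
Conditions: PdCl2(PPh3)2 (3 mol%), CuI (5 mol%), Et3N, 70 °C
Reagents that add atoms: none
Why: Sonogashira coupling attaches the two-carbon unit of the future pyranone to ring B.

Step 15
Reactants: 26 silyl alkyne
Product: 27 1-ethynyl-2,4-bis(methoxymethoxy)benzene
Conditions: K2CO3 (10 mol%), MeOH, rt
Reagents that add atoms: none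
Why: Base-catalysed methanolysis of the C–Si bond (protodesilylation) frees the terminal alkyne without touching the MOM ethers.

Step 16
Reactants: 24 3-bromo-2-hydroxy-4,6-bis(methoxymethoxy)benzaldehyde; 27 1-ethynyl-2,4-bis(methoxymethoxy)benzene
Product: 29 2-bromo-6-{3-[2,4-bis(MOMO)phenyl]-1-hydroxyprop-2-yn-1-yl}-3,5-bis(methoxymethoxy)phenol, via lithium acetylide 28 (not isolated)
Conditions: 27 (2.2 equiv), n-BuLi (2.1 equiv), THF, −78 °C; 24, −78 → 0 °C; H2O
Reagents that add atoms: none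
Why: 1,2-Addition of the acetylide to the aldehyde (the first equivalent only deprotonates the phenol and is recovered as 27) builds the C3 chain of the flavone.

Step 17
Reactants: 29 propargylic alcohol
Product: 31 8-bromo-2-[2,4-bis(MOMO)phenyl]-5,7-bis(methoxymethoxy)-4H-chromen-4-one, via ynone 30 (not isolated)
Conditions: MnO2, CH2Cl2, rt; then Et2NH, EtOH, 60 °C
Reagents that add atoms: none
Why: MnO2 oxidation then amine-mediated 6-endo oxa-Michael cyclisation (through the β-enaminone) closes the pyranone; the phenol oxygen next to the C–Br carbon becomes O1, so bromine ends up at C8.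

Step 18
Reactants: 31 8-bromoflavone; 4 1-bromo-3-methylbut-2-ene
Product: 33 8-bromo-2-[2,4-bis(MOMO)phenyl]-5,7-bis(methoxymethoxy)-3-prenyl-4H-chromen-4-one, via 3-lithioflavone 32 (not isolated)
Conditions: LiN(iPr)2, THF, −78 °C; CuI (10 mol%), 4, −78 → −30 °C
Reagents that add atoms: none
Why: Deprotonation of the only pyranone C–H (C3, α to the carbonyl) and SN2 allylation install the prenyl group, while the amide base leaves the aryl bromide alone.

Step 19
Reactants: 20 cyclohexenyl boronate (3S,5S,6R); 33 8-bromo-3-prenylflavone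
Product: 34 8-[(3S,5S,6R)-5-[2,4-bis(MOMO)phenyl]-6-{(TBS-oxy)[2,4-bis(MOMO)-3-prenylphenyl]methyl}-3-methylcyclohex-1-en-1-yl]-2-[2,4-bis(MOMO)phenyl]-5,7-bis(methoxymethoxy)-3-prenyl-4H-chromen-4-one
Conditions: Pd(OAc)2 (5 mol%), SPhos (10 mol%), K3PO4, toluene/H2O (10:1), 90 °C
Reagents that add atoms: none
Why: Suzuki–Miyaura coupling with a bulky biarylphosphine joins the two halves at C8 and fixes the double bond position; no stereocentre is touched.

Step 20
Reactants: 34 coupled silyl ether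
Product: 35 8-[(3S,5S,6R)-5-[2,4-bis(MOMO)phenyl]-6-{hydroxy[2,4-bis(MOMO)-3-prenylphenyl]methyl}-3-methylcyclohex-1-en-1-yl]-2-[2,4-bis(MOMO)phenyl]-5,7-bis(methoxymethoxy)-3-prenyl-4H-chromen-4-one
Conditions: Bu4NF, AcOH (1:1), THF, 0 °C → rt
Reagents that add atoms: none
Why: Buffered fluoride desilylation frees the carbinol without exposing the flavone to strong base.

Step 21
Reactants: 35 carbinol
Product: 36 8-[(3S,5S,6R)-6-[2,4-bis(MOMO)-3-prenylbenzoyl]-5-[2,4-bis(MOMO)phenyl]-3-methylcyclohex-1-en-1-yl]-2-[2,4-bis(MOMO)phenyl]-5,7-bis(methoxymethoxy)-3-prenyl-4H-chromen-4-one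
Conditions: Dess–Martin periodinane, CH2Cl2, 0 °C → rt
Reagents that add atoms: none
Why: Dess–Martin oxidation gives the aryl ketone under near-neutral conditions, so the now α-keto and allylic C6–H does not epimerise and the double bond stays in place.

Step 22
Reactants: 36 octa-MOM ether
Product: 37 8-[(3S,5S,6R)-6-[2,4-dihydroxy-3-prenylbenzoyl]-5-(2,4-dihydroxyphenyl)-3-methylcyclohex-1-en-1-yl]-2-(2,4-dihydroxyphenyl)-5,7-dihydroxy-3-prenyl-4H-chromen-4-one (CNP0314407.1)
Conditions: 3 M aq HCl, MeOH, 40 °C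
Reagents that add atoms: none
Why: Acid-catalysed acetal exchange with methanol removes all eight MOM groups under conditions mild enough for the prenyl groups, and the three stereocentres set in steps 5 and 7 are not involved.

## Compound list

1 | resorcinol | Oc1cccc(O)c1 | starting material
2 | 1,3-bis(methoxymethoxy)benzene | COCOc1cccc(OCOC)c1 | intermediate
3 | 1-bromo-2,4-bis(methoxymethoxy)benzene | COCOc1ccc(Br)c(OCOC)c1 | intermediate
4 | 1-bromo-3-methylbut-2-ene (prenyl bromide) | CC(C)=CCBr | starting material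
5 | [2,6-bis(methoxymethoxy)phenyl]lithium | COCOc1cccc(OCOC)c1[Li] | intermediate (not isolated)
6 | 1,3-bis(methoxymethoxy)-2-(3-methylbut-2-en-1-yl)benzene | COCOc1cccc(OCOC)c1CC=C(C)C | intermediate
7 | [2,4-bis(methoxymethoxy)-3-(3-methylbut-2-en-1-yl)phenyl]lithium | COCOc1ccc([Li])c(OCOC)c1CC=C(C)C | intermediate (not isolated)
8 | 2,4-bis(methoxymethoxy)-3-(3-methylbut-2-en-1-yl)benzaldehyde | COCOc1ccc(C=O)c(OCOC)c1CC=C(C)C | intermediate
9 | (E)-but-2-enal (crotonaldehyde) | C/C=C/C=O | starting material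
10 | methyl 3-oxobutanoate (methyl acetoacetate) | COC(=O)CC(C)=O | starting material
11 | methyl (3S)-2-acetyl-3-methyl-5-oxopentanoate (C2 epimers) | O=CC[C@H](C)C(C(C)=O)C(=O)OC | intermediate (not isolated)
12 | methyl (6S)-6-methyl-2-oxocyclohex-3-ene-1-carboxylate (C1 epimers) | C[C@H]1CC=CC(=O)C1C(=O)OC | intermediate
13 | (5S)-5-methylcyclohex-2-en-1-one | C[C@H]1CC=CC(=O)C1 | intermediate
14 | [2,4-bis(methoxymethoxy)phenyl]magnesium bromide | COCOc1ccc([Mg]Br)c(OCOC)c1 | intermediate (not isolated)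
15 | bromomagnesium (3S,5S)-3-[2,4-bis(methoxymethoxy)phenyl]-5-methylcyclohex-1-en-1-olate | Br[Mg]OC1=C[C@@H](c2ccc(OCOC)cc2OCOC)C[C@H](C)C1 | intermediate (not isolated)
16 | (2S,3S,5S)-3-[2,4-bis(methoxymethoxy)phenyl]-2-{hydroxy[2,4-bis(methoxymethoxy)-3-(3-methylbut-2-en-1-yl)phenyl]methyl}-5-methylcyclohexan-1-one (carbinol epimers) | CC(C)=CCc1c(OCOC)ccc(C(O)[C@H]2C(=O)C[C@@H](C)C[C@@H]2c2ccc(OCOC)cc2OCOC)c1OCOC | intermediate
17 | (2S,3S,5S)-3-[2,4-bis(methoxymethoxy)phenyl]-2-{[(tert-butyldimethylsilyl)oxy][2,4-bis(methoxymethoxy)-3-(3-methylbut-2-en-1-yl)phenyl]methyl}-5-methylcyclohexan-1-one | CC(C)=CCc1c(OCOC)ccc(C(O[Si](C)(C)C(C)(C)C)[C@H]2C(=O)C[C@@H](C)C[C@@H]2c2ccc(OCOC)cc2OCOC)c1OCOC | intermediate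
18 | potassium (3S,5S,6S)-5-[2,4-bis(methoxymethoxy)phenyl]-6-{[(tert-butyldimethylsilyl)oxy][2,4-bis(methoxymethoxy)-3-(3-methylbut-2-en-1-yl)phenyl]methyl}-3-methylcyclohex-1-en-1-olate | CC(C)=CCc1c(OCOC)ccc(C(O[Si](C)(C)C(C)(C)C)[C@H]2C([O-])=C[C@@H](C)C[C@@H]2c2ccc(OCOC)cc2OCOC)c1OCOC.[K+] | intermediate (not isolated)
19 | (3S,5S,6S)-5-[2,4-bis(methoxymethoxy)phenyl]-6-{[(tert-butyldimethylsilyl)oxy][2,4-bis(methoxymethoxy)-3-(3-methylbut-2-en-1-yl)phenyl]methyl}-3-methylcyclohex-1-en-1-yl trifluoromethanesulfonate | CC(C)=CCc1c(OCOC)ccc(C(O[Si](C)(C)C(C)(C)C)[C@H]2C(OS(=O)(=O)C(F)(F)F)=C[C@@H](C)C[C@@H]2c2ccc(OCOC)cc2OCOC)c1OCOC | intermediate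
20 | 2-[(3S,5S,6R)-5-[2,4-bis(methoxymethoxy)phenyl]-6-{[(tert-butyldimethylsilyl)oxy][2,4-bis(methoxymethoxy)-3-(3-methylbut-2-en-1-yl)phenyl]methyl}-3-methylcyclohex-1-en-1-yl]-4,4,5,5-tetramethyl-1,3,2-dioxaborolane | CC(C)=CCc1c(OCOC)ccc(C(O[Si](C)(C)C(C)(C)C)[C@H]2C(B3OC(C)(C)C(C)(C)O3)=C[C@@H](C)C[C@@H]2c2ccc(OCOC)cc2OCOC)c1OCOC | intermediate
21 | 2-[3,5-bis(methoxymethoxy)phenyl]-4,4,5,5-tetramethyl-1,3,2-dioxaborolane | COCOc1cc(OCOC)cc(B2OC(C)(C)C(C)(C)O2)c1 | intermediate (not isolated)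
22 | 3,5-bis(methoxymethoxy)phenol | COCOc1cc(O)cc(OCOC)c1 | intermediate
23 | 2-hydroxy-4,6-bis(methoxymethoxy)benzaldehyde | O=Cc1c(O)cc(OCOC)cc1OCOC | intermediate
24 | 3-bromo-2-hydroxy-4,6-bis(methoxymethoxy)benzaldehyde | O=Cc1c(O)c(Br)c(OCOC)cc1OCOC | intermediate
25 | ethynyltrimethylsilane | C#C[Si](C)(C)C | starting material
26 | {[2,4-bis(methoxymethoxy)phenyl]ethynyl}trimethylsilane | COCOc1ccc(C#C[Si](C)(C)C)c(OCOC)c1 | intermediate
27 | 1-ethynyl-2,4-bis(methoxymethoxy)benzene | COCOc1ccc(C#C)c(OCOC)c1 | intermediate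
28 | lithium [2,4-bis(methoxymethoxy)phenyl]acetylide | COCOc1ccc(C#C[Li])c(OCOC)c1 | intermediate (not isolated)
29 | 2-bromo-6-{3-[2,4-bis(methoxymethoxy)phenyl]-1-hydroxyprop-2-yn-1-yl}-3,5-bis(methoxymethoxy)phenol (racemic carbinol) | COCOc1ccc(C#CC(O)c2c(O)c(Br)c(OCOC)cc2OCOC)c(OCOC)c1 | intermediate
30 | 1-[3-bromo-2-hydroxy-4,6-bis(methoxymethoxy)phenyl]-3-[2,4-bis(methoxymethoxy)phenyl]prop-2-yn-1-one | COCOc1ccc(C#CC(=O)c2c(O)c(Br)c(OCOC)cc2OCOC)c(OCOC)c1 | intermediate (not isolated)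
31 | 8-bromo-2-[2,4-bis(methoxymethoxy)phenyl]-5,7-bis(methoxymethoxy)-4H-chromen-4-one | COCOc1ccc(-c2cc(=O)c3c(OCOC)cc(OCOC)c(Br)c3o2)c(OCOC)c1 | intermediate
32 | {8-bromo-2-[2,4-bis(methoxymethoxy)phenyl]-5,7-bis(methoxymethoxy)-4-oxo-4H-chromen-3-yl}lithium | COCOc1ccc(-c2oc3c(Br)c(OCOC)cc(OCOC)c3c(=O)c2[Li])c(OCOC)c1 | intermediate (not isolated)
33 | 8-bromo-2-[2,4-bis(methoxymethoxy)phenyl]-5,7-bis(methoxymethoxy)-3-(3-methylbut-2-en-1-yl)-4H-chromen-4-one | COCOc1ccc(-c2oc3c(Br)c(OCOC)cc(OCOC)c3c(=O)c2CC=C(C)C)c(OCOC)c1 | intermediate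
34 | 8-[(3S,5S,6R)-5-[2,4-bis(methoxymethoxy)phenyl]-6-{[(tert-butyldimethylsilyl)oxy][2,4-bis(methoxymethoxy)-3-(3-methylbut-2-en-1-yl)phenyl]methyl}-3-methylcyclohex-1-en-1-yl]-2-[2,4-bis(methoxymethoxy)phenyl]-5,7-bis(methoxymethoxy)-3-(3-methylbut-2-en-1-yl)-4H-chromen-4-one | CC(C)=CCc1c(OCOC)ccc(C(O[Si](C)(C)C(C)(C)C)[C@H]2C(c3c(OCOC)cc(OCOC)c4c(=O)c(CC=C(C)C)c(-c5ccc(OCOC)cc5OCOC)oc34)=C[C@@H](C)C[C@@H]2c2ccc(OCOC)cc2OCOC)c1OCOC | intermediate
35 | 8-[(3S,5S,6R)-5-[2,4-bis(methoxymethoxy)phenyl]-6-{hydroxy[2,4-bis(methoxymethoxy)-3-(3-methylbut-2-en-1-yl)phenyl]methyl}-3-methylcyclohex-1-en-1-yl]-2-[2,4-bis(methoxymethoxy)phenyl]-5,7-bis(methoxymethoxy)-3-(3-methylbut-2-en-1-yl)-4H-chromen-4-one | CC(C)=CCc1c(OCOC)ccc(C(O)[C@H]2C(c3c(OCOC)cc(OCOC)c4c(=O)c(CC=C(C)C)c(-c5ccc(OCOC)cc5OCOC)oc34)=C[C@@H](C)C[C@@H]2c2ccc(OCOC)cc2OCOC)c1OCOC | intermediate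
36 | 8-[(3S,5S,6R)-6-[2,4-bis(methoxymethoxy)-3-(3-methylbut-2-en-1-yl)benzoyl]-5-[2,4-bis(methoxymethoxy)phenyl]-3-methylcyclohex-1-en-1-yl]-2-[2,4-bis(methoxymethoxy)phenyl]-5,7-bis(methoxymethoxy)-3-(3-methylbut-2-en-1-yl)-4H-chromen-4-one | CC(C)=CCc1c(OCOC)ccc(C(=O)[C@H]2C(c3c(OCOC)cc(OCOC)c4c(=O)c(CC=C(C)C)c(-c5ccc(OCOC)cc5OCOC)oc34)=C[C@@H](C)C[C@@H]2c2ccc(OCOC)cc2OCOC)c1OCOC | intermediate
37 | 8-[(3S,5S,6R)-6-[2,4-dihydroxy-3-(3-methylbut-2-en-1-yl)benzoyl]-5-(2,4-dihydroxyphenyl)-3-methylcyclohex-1-en-1-yl]-2-(2,4-dihydroxyphenyl)-5,7-dihydroxy-3-(3-methylbut-2-en-1-yl)-4H-chromen-4-one (CNP0314407.1) | CC(C)=CCc1c(O)ccc(C(=O)[C@H]2C(c3c(O)cc(O)c4c(=O)c(CC=C(C)C)c(-c5ccc(O)cc5O)oc34)=C[C@@H](C)C[C@@H]2c2ccc(O)cc2O)c1O | target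

## Totals

Total step count: 22.
Longest linear sequence: 11 steps (for example steps 1, 11, 12, 13, 16, 17, 18, 19, 20, 21, 22).

## Three steps most likely to fail

Step 19 (Suzuki–Miyaura union). Both partners are hindered: the aryl bromide sits between two oxygen substituents and the alkenyl boron is next to a fully substituted ring carbon, so transmetalation may stall or 20 may protodeboronate. The fallback sets out from triflate 19. Stannylation with Me3SnSnMe3, Pd(PPh3)4 and LiCl in dioxane at 90 °C gives [(3S,5S,6S)-5-[2,4-bis(methoxymethoxy)phenyl]-6-{[(tert-butyldimethylsilyl)oxy][2,4-bis(methoxymethoxy)-3-(3-methylbut-2-en-1-yl)phenyl]methyl}-3-methylcyclohex-1-en-1-yl]trimethylstannane F2. A copper-assisted Stille coupling of this stannane with 33 (Pd(PtBu3)2, CuI, CsF, DMF, 45 °C) comes back to the route at 34.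

Step 18 (C3 lithiation and prenylation). The 3-lithioflavone may ring-open to the ynone phenoxide, or alkylate slowly or at the tertiary allyl terminus. The fallback sets out from 31. Zincation at C3 with (tmp)ZnCl·LiCl (THF, 25 °C) and an iodine quench give 8-bromo-3-iodo-2-[2,4-bis(methoxymethoxy)phenyl]-5,7-bis(methoxymethoxy)-4H-chromen-4-one F1. A Stille coupling with tributyl(3-methylbut-2-en-1-yl)stannane (Pd2(dba)3, AsPh3, DMF, 60 °C) at the much more reactive C3–I bond comes back to the route at 33.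

Step 22 (eightfold MOM cleavage). Protic acid can cyclise the ortho-prenyl phenols to chromans or shift the ring double bond. The fallback sets out from 36. Non-protic acetal-to-silyl exchange with Et3SiOTf and 2,2'-bipyridyl in CH2Cl2 at 0 °C gives 8-[(3S,5S,6R)-6-{2,4-bis[(triethylsilyl)oxy]-3-(3-methylbut-2-en-1-yl)benzoyl}-5-{2,4-bis[(triethylsilyl)oxy]phenyl}-3-methylcyclohex-1-en-1-yl]-2-{2,4-bis[(triethylsilyl)oxy]phenyl}-3-(3-methylbut-2-en-1-yl)-5,7-bis[(triethylsilyl)oxy]-4H-chromen-4-one F3. Desilylation with HF·pyridine in THF at 0 °C comes back to the route at 37.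

## Further compounds

F1 | step 18 | 8-bromo-3-iodo-2-[2,4-bis(methoxymethoxy)phenyl]-5,7-bis(methoxymethoxy)-4H-chromen-4-one | COCOc1ccc(-c2oc3c(Br)c(OCOC)cc(OCOC)c3c(=O)c2I)c(OCOC)c1
F2 | step 19 | [(3S,5S,6S)-5-[2,4-bis(methoxymethoxy)phenyl]-6-{[(tert-butyldimethylsilyl)oxy][2,4-bis(methoxymethoxy)-3-(3-methylbut-2-en-1-yl)phenyl]methyl}-3-methylcyclohex-1-en-1-yl]trimethylstannane | CC(C)=CCc1c(OCOC)ccc(C(O[Si](C)(C)C(C)(C)C)[C@H]2C([Sn](C)(C)C)=C[C@@H](C)C[C@@H]2c2ccc(OCOC)cc2OCOC)c1OCOC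
F3 | step 22 | 8-[(3S,5S,6R)-6-{2,4-bis[(triethylsilyl)oxy]-3-(3-methylbut-2-en-1-yl)benzoyl}-5-{2,4-bis[(triethylsilyl)oxy]phenyl}-3-methylcyclohex-1-en-1-yl]-2-{2,4-bis[(triethylsilyl)oxy]phenyl}-3-(3-methylbut-2-en-1-yl)-5,7-bis[(triethylsilyl)oxy]-4H-chromen-4-one | CC(C)=CCc1c(O[Si](CC)(CC)CC)ccc(C(=O)[C@H]2C(c3c(O[Si](CC)(CC)CC)cc(O[Si](CC)(CC)CC)c4c(=O)c(CC=C(C)C)c(-c5ccc(O[Si](CC)(CC)CC)cc5O[Si](CC)(CC)CC)oc34)=C[C@@H](C)C[C@@H]2c2ccc(O[Si](CC)(CC)CC)cc2O[Si](CC)(CC)CC)c1O[Si](CC)(CC)CC
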